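**Remark on the chemistry.** The given structure defines only C3 (S). It carries no descriptor for the C7–C8' biaryl axis, so the axis is left uncontrolled; if its two rotamers prove separable, both are the structure as drawn.

**Locants.** Isoquinoline numbering is used for the heterocycle (C1, N2, C3, C4, C4a, C5 to C8, C8a). The naphthalene carries primed locants: C8' is bonded to C7, OMe sits on C5', OH on C4', CH3 on C2'. Intermediates use the locants of the atoms they become.

**Numbering used throughout.**
- Naphthalene half: 1 silylaryl triflate, 2 acetylacetone, 3 3-methoxybenzyne, 4 diketone, 5 naphthol, 6 naphthyl pivalate, 7 bromonaphthyl pivalate.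
- Benzo-ring half: 8 5-bromovanillin, 9 aryl formate, 10 bromo(methoxy)hydroquinone, 11 its bis(methoxymethyl) ether, 12 aryllithium from 11, 13 arylsilane, 14 aryllithium from 13 (lithium on C7), 15 arylzinc chloride.
- After coupling: 16 biaryl, 17 biaryl hydroquinone, 18 biaryl bis(triflate) with silicon on C4a, 19 aryne (C4a≡C8a), 20 biaryl diketone, 21 (S)-amino ketone, 22 protected dihydroisoquinoline, 23 target.

## Analysis of the target

The target is a 7,8'-linked naphthylisoquinoline. A 1,3-dimethyl-3,4-dihydroisoquinoline has a benzo ring (C4a–C5–C6–C7–C8–C8a) that carries OH on C6 and OMe on C8, and C7 is bonded to C8' of a 4'-hydroxy-5'-methoxy-2'-methylnaphthalene. The only stereocentre is C3 (S), between N2 and the benzylic C4; it has no partner to be related to, and the axis carries no descriptor. The sensitive groups are the cyclic ketimine C1=N2 (reducible, enolisable through the C1 methyl group) and two electron-rich free phenols (O6–H, O4'–H), each beside a methyl ether that has to stay (O8, O5'). The synthesis is hard for three reasons. The benzo ring bears five different substituents, so every position has to be addressed regiospecifically. The C7–C8' bond lies between two oxygens and next to the peri position C1'. Two pairs of oxygens (O6/O8 and O4'/O5') must end differentiated. The feature that invites the strategy is the pair of neighbouring carbons C4a and C8a. C4a carries C4H2–C3(CH3) and C8a carries C1(CH3)=N2, which are a 2-oxopropyl and an acetyl group once nitrogen is taken out. These are the two halves of acetylacetone cut at its C2–C3 bond, and the acetyl half sits on the carbon beside the C8 methoxy group. The naphthalene shows the same pattern: C4'(OH) is an acetyl carbon on C4a' beside the C5' methoxy group, and C1'–C2'(CH3) is a 2-oxopropyl group on C8a'.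

## Retrosynthetic reasoning

**23 from 22.** The O6–S and O4'–acyl bonds are cut last. The triflate on O6 and the pivalate on O4' are both inert to the conditions of the key step and both fall to basic hydrolysis, so one operation ends the route and the imine is not touched.

**22 from 20.** The C3–N2 and C1=N2 bonds are cut together, as in the presumed biosynthesis: diketone 20 is aminated at the 2-oxopropyl carbonyl only, and the amine 21 condenses with the acetyl group on C8a. The forward step has to discriminate the two ketones and set C3 (S). An enzymatic transamination does both, because the acetyl group between two ortho substituents is not a substrate and the methyl/arylmethyl pair is told apart well by such enzymes.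

**20 from 18 and 2 (key disconnection).** The C4a–C4 and C8a–C1 bonds are cut in one stroke. Both come from a single molecule of acetylacetone 2, whose C2–C3 bond is inserted across aryne 19 (C4a≡C8a). The cut is made here because all five non-aromatic carbons of the heterocycle then arrive in one step on a benzo ring that already carries the biaryl bond and both oxygens in their final pattern. No cyclisation onto a ring with two competing ortho positions is needed, and no coupling next to the imine. The forward reaction must add the enolate carbon to C4a and leave the acyl group on C8a; the C8 methoxy group beside the triple bond dictates exactly this.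

**18 from 17 and 16.** The aryne precursor needs a leaving group on C8a and silicon on C4a. O8a and O6 are para to each other (a hydroquinone), so they never have to be told apart: both are masked as methoxymethyl ethers while organolithium chemistry is done, and both become triflates afterwards. Only the triflate on C8a has an ortho silicon and is lost in the key step; the one on C6 serves as the phenol protecting group.

**16 from 13 and 7.** The C7–C8' bond is cut next. C7 is the only ring position between two alkoxy groups in 13, so it is lithiated selectively (14), transmetalated (15) and coupled with bromide 7. Doing this before the heterocycle exists keeps the hindered coupling away from the imine and the stereocentre.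

**13 from 8.** The silicon on C4a is traced back to the bromine of commercial 5-bromovanillin 8, which already has OMe and OH in the right places. The formyl carbon marks C6, and a Dakin oxidation turns it into O6 (10); protection (11) and bromine–lithium exchange (12) give 13. The substitution pattern therefore comes from the starting material and not from a selectivity.

**7 from 1 and 2.** The naphthalene is cut at C4a'–C4' and C8a'–C1' by the same logic: 3-methoxybenzyne 3 and acetylacetone 2 give diketone 4, whose aldol condensation gives naphthol 5 with OH peri to OMe. Acylation (6) switches off the oxygenated ring, so bromination goes para to the methoxy group at C8' (7). Both halves of the alkaloid thus come from an aryne and 2, which mirrors the biosynthetic idea of one diketone type for both halves.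

## Alternatives that were turned down

**Alternative 1:** the textbook route. Disconnection: C8a–C1 by Bischler–Napieralski cyclisation of the (S)-acetamide A1, then iodination to the 7-iodo-dihydroisoquinoline A2 and a palladium-catalysed coupling at C7 with the naphthalene half as the last C–C bond. It was turned down for four reasons.
- The two ring positions ortho to the side chain of A1 are each para to one alkoxy group and nearly equal in activation, so the cyclisation would give both the 6-benzyloxy-8-methoxy and the 6-methoxy-8-benzyloxy ring.
- The halogenation has to choose C7, the more hindered of two activated positions (C5 and C7).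
- The most hindered bond of the molecule would be made at the end, beside a basic and reducible imine.
- A1 needs its own asymmetric synthesis of several steps, so the route is longer and its regiochemical problems stay open.

**Alternative 2:** biomimetic oxidative phenol coupling. Disconnection: C7–C8' between the free phenol A3 and naphthol 5, with a one-electron oxidant as the forward key step. It was turned down because the spin and charge density of oxidised 5 lies ortho and para to its free OH, at C3' and C1' in the methyl-bearing ring. C8' is para to the methyl ether and is not activated. A3 can also react at C5 as well as C7, and both partners can dimerise. To direct the coupling to C8' the methylation pattern of the naphthalene would have to be inverted and restored, which costs the steps the coupling saves.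

**Alternative 3:** an aryne for the biaryl bond. Disconnection: C7–C8' by addition of aryllithium 14 to the 1,2-naphthalyne A4 (C7'≡C8'). It was turned down because the new bond has to form at the α carbon C8', which is peri-hindered. A bulky aryl nucleophile adds to a 1,2-naphthalyne mainly at the β carbon, and the target has only hydrogen at C6' and C7', so no group beside the triple bond can reverse this. The main product would be the wrong isomer A5, and a removable directing group at C6' would add steps.

Key step: step 10

## Route

Step 1
Reactants: 1 3-methoxy-2-(trimethylsilyl)phenyl trifluoromethanesulfonate; 2 pentane-2,4-dione (acetylacetone)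
Product: 5 8-methoxy-3-methylnaphthalen-1-ol, via 3-methoxybenzyne 3 (not isolated), via 1-(2-acetyl-3-methoxyphenyl)propan-2-one 4 (not isolated)
Conditions: CsF, MeCN, 80 °C; then NaOMe, MeOH, 65 °C; HCl (aq) quench
Reagents that add atoms: none
Why: Aryne acyl-alkylation (σ-insertion of an aryne into the C–C bond of a 1,3-diketone): the enolate carbon adds meta to OMe and the acetyl group ends ortho to it. Methoxide then drives the intramolecular aldol condensation of the acetyl methyl group onto the unhindered 2-oxopropyl ketone and aromatisation, which should give the 1-naphthol with OH peri to OMe.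

Step 2
Reactants: 5 8-methoxy-3-methylnaphthalen-1-ol
Product: 6 8-methoxy-3-methylnaphthalen-1-yl 2,2-dimethylpropanoate
Conditions: PivCl, Et3N, DMAP (cat.), CH2Cl2, 0 °C to rt
Reagents that add atoms: pivaloyl chloride, CC(C)(C)C(Cl)=O
Why: DMAP-catalysed O-acylation. The pivalate deactivates the methyl-bearing ring for step 3, is inert to organozinc reagents and to fluoride, and is removed in the last step.

Step 3
Reactants: 6 8-methoxy-3-methylnaphthalen-1-yl 2,2-dimethylpropanoate
Product: 7 5-bromo-8-methoxy-3-methylnaphthalen-1-yl 2,2-dimethylpropanoate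
Conditions: NBS, MeCN, 0 °C to rt, dark
Reagents that add atoms: N-bromosuccinimide, O=C1CCC(=O)N1Br
Why: Electrophilic aromatic bromination. The methoxy group is the only strong donor left and directs to its para α-position (C8'), while the acyloxy-substituted ring is switched off.

Step 4
Reactants: 8 3-bromo-4-hydroxy-5-methoxybenzaldehyde (5-bromovanillin)
Product: 10 2-bromo-6-methoxybenzene-1,4-diol, via 3-bromo-4-hydroxy-5-methoxyphenyl formate 9 (not isolated)
Conditions: H2O2 (30% aq), NaOH, THF/H2O, 0 °C to rt, argon; Na2S2O4/HCl work-up
Reagents that add atoms: hydrogen peroxide, OO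
Why: Dakin oxidation: the hydroperoxide adduct of the aldehyde rearranges by aryl migration, which the para phenoxide favours, and the formate is hydrolysed in the same flask. The formyl carbon becomes O6 and the bromine stays ortho to the oxygen that becomes O8a.

Step 5
Reactants: 10 2-bromo-6-methoxybenzene-1,4-diol
Product: 11 1-bromo-3-methoxy-2,5-bis(methoxymethoxy)benzene
Conditions: NaH, MOMCl, DMF, 0 °C to rt, argon
Reagents that add atoms: chloromethyl methyl ether, COCCl
Why: Twofold O-alkylation of the hydroquinone dianion. The two oxygens need no differentiation, and the acetal on O6 later acts as directing group for the metalation at C7.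

Step 6
Reactants: 11 1-bromo-3-methoxy-2,5-bis(methoxymethoxy)benzene
Product: 13 [3-methoxy-2,5-bis(methoxymethoxy)phenyl]trimethylsilane, via [3-methoxy-2,5-bis(methoxymethoxy)phenyl]lithium 12 (not isolated)
Conditions: n-BuLi, THF, −78 °C; TMSCl, −78 °C to rt
Reagents that add atoms: n-butyllithium, CCCC[Li] (lithium in 12); chlorotrimethylsilane, C[Si](C)(C)Cl
Why: Bromine–lithium exchange is much faster than ring deprotonation at −78 °C, and the aryllithium, held by the ortho acetal oxygen, is silylated. The silicon therefore sits on C4a, where the bromine of 8 was.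

Step 7
Reactants: 13 [3-methoxy-2,5-bis(methoxymethoxy)phenyl]trimethylsilane; 7 5-bromo-8-methoxy-3-methylnaphthalen-1-yl 2,2-dimethylpropanoate
Product: 16 8-methoxy-5-[2-methoxy-3,6-bis(methoxymethoxy)-4-(trimethylsilyl)phenyl]-3-methylnaphthalen-1-yl 2,2-dimethylpropanoate, via aryllithium 14 (not isolated), via arylzinc chloride 15 (not isolated)
Conditions: n-BuLi, TMEDA, THF, 0 °C; ZnCl2, 0 °C to rt; then 7, Pd2(dba)3 (cat.), RuPhos (cat.), 65 °C
Reagents that add atoms: n-butyllithium, CCCC[Li] (lithium in 14); zinc dichloride, Cl[Zn]Cl (zinc and chlorine in 15)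
Why: Directed ortho-metalation at C7, the only position between two alkoxy groups; C5 has one directing group and the bulky silyl neighbour. Transmetalation to zinc and Negishi coupling with a dialkylbiarylphosphine ligand should make the tri-ortho-substituted biaryl bond. The arylzinc does not attack the pivalate.

Step 8
Reactants: 16 8-methoxy-5-[2-methoxy-3,6-bis(methoxymethoxy)-4-(trimethylsilyl)phenyl]-3-methylnaphthalen-1-yl 2,2-dimethylpropanoate
Product: 17 5-[3,6-dihydroxy-2-methoxy-4-(trimethylsilyl)phenyl]-8-methoxy-3-methylnaphthalen-1-yl 2,2-dimethylpropanoate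
Conditions: ZnBr2, n-PrSH, CH2Cl2, 0 °C to rt, argon
Reagents that add atoms: none
Why: Lewis acid/thiol cleavage of both methoxymethyl ethers. It is fast and nearly neutral, so the aryl–silicon bond ortho to the new phenol and the pivalate should survive; the hydroquinone is used at once.

Step 9
Reactants: 17 5-[3,6-dihydroxy-2-methoxy-4-(trimethylsilyl)phenyl]-8-methoxy-3-methylnaphthalen-1-yl 2,2-dimethylpropanoate
Product: 18 8-methoxy-5-[2-methoxy-3,6-bis(trifluoromethanesulfonyloxy)-4-(trimethylsilyl)phenyl]-3-methylnaphthalen-1-yl 2,2-dimethylpropanoate
Conditions: Tf2O, pyridine, CH2Cl2, −20 to 0 °C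
Reagents that add atoms: trifluoromethanesulfonic anhydride, O=S(=O)(OS(=O)(=O)C(F)(F)F)C(F)(F)F
Why: O-Sulfonylation of both phenols. The triflate on C8a with its ortho silicon is the aryne precursor, and the triflate on C6 is a fluoride-stable, non-nucleophilic mask of the C6 phenol.

Step 10
Reactants: 18 8-methoxy-5-[2-methoxy-3,6-bis(trifluoromethanesulfonyloxy)-4-(trimethylsilyl)phenyl]-3-methylnaphthalen-1-yl 2,2-dimethylpropanoate; 2 pentane-2,4-dione (acetylacetone)
Product: 20 5-[3-acetyl-2-methoxy-4-(2-oxopropyl)-6-(trifluoromethanesulfonyloxy)phenyl]-8-methoxy-3-methylnaphthalen-1-yl 2,2-dimethylpropanoate, via aryne 19 (not isolated)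
Conditions: 2 (excess), CsF, MeCN, 60–80 °C
Reagents that add atoms: none
Why: Aryne acyl-alkylation, the σ-insertion of an aryne into the C2–C3 bond of a 1,3-diketone. CsF attacks silicon on C4a and the triflate on C8a leaves, which gives aryne 19; the C6 triflate has no ortho silicon and stays. The cesium enolate of 2 adds through its central carbon to C4a, the aryne carbon remote from the C8 methoxy group: the inductively withdrawing oxygen beside C8a distorts the triple bond so that C4a is the more electrophilic end and the carbanion developing on C8a is stabilised, and C4a is also the unhindered end (C5–H). The aryl anion on C8a then adds to one acetyl carbonyl (4-exo-trig) to a benzocyclobutenoxide, which fragments by retro-aldol cleavage of the former C2–C3 bond of 2; this leaves the acetyl group on C8a and, after protonation by excess 2, the 2-oxopropyl group on C4a. No ring of the product is closed (the four-membered ring is transient) and no stereocentre is formed; the step makes both new C–C bonds and delivers all five non-aromatic carbons of the heterocycle. The selectivity needed is the regioselectivity of the enolate addition, which the C8 methoxy group secures, and the survival of 20, which the excess of the far more acidic 2 secures by buffering the medium against the aldol condensation used on purpose in step 1.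

Step 11
Reactants: 20 5-[3-acetyl-2-methoxy-4-(2-oxopropyl)-6-(trifluoromethanesulfonyloxy)phenyl]-8-methoxy-3-methylnaphthalen-1-yl 2,2-dimethylpropanoate
Product: 22 8-methoxy-5-[(3S)-8-methoxy-1,3-dimethyl-6-(trifluoromethanesulfonyloxy)-3,4-dihydroisoquinolin-7-yl]-3-methylnaphthalen-1-yl 2,2-dimethylpropanoate, via amino ketone 21 (not isolated)
Conditions: (S)-selective ω-transaminase (for example the enzyme from Vibrio fluvialis or an engineered variant), pyridoxal 5'-phosphate (cat.), isopropylamine, HEPES buffer pH 8, DMSO (20% v/v), 30 °C
Reagents that add atoms: isopropylamine, CC(C)N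
Why: Biomimetic transaminase-triggered cyclisation of a 1,5-diketone. The enzyme should aminate only the 2-oxopropyl ketone (methyl in the small pocket, arylmethyl in the large one, hence S at C3), because the acetyl group between two ortho substituents is not accepted. Amine 21 then closes the ring by 6-exo-trig addition to that acetyl group and loss of water, which also pulls the transamination equilibrium.

Step 12
Reactants: 22 8-methoxy-5-[(3S)-8-methoxy-1,3-dimethyl-6-(trifluoromethanesulfonyloxy)-3,4-dihydroisoquinolin-7-yl]-3-methylnaphthalen-1-yl 2,2-dimethylpropanoate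
Product: 23 (3S)-7-(5-hydroxy-4-methoxy-7-methylnaphthalen-1-yl)-8-methoxy-1,3-dimethyl-3,4-dihydroisoquinolin-6-ol
Conditions: Et4NOH (aq), 1,4-dioxane, rt to 45 °C, argon; then NH4Cl (aq)
Reagents that add atoms: none
Why: Hydroxide cleaves the aryl triflate at sulfur (S–O cleavage, the aryl oxygen is kept) and the pivalate at the acyl carbon. The cyclic ketimine and both methyl ethers are inert to base, and C3 has no acidic hydrogen that could epimerise it.

## Compound list

1 | 3-methoxy-2-(trimethylsilyl)phenyl trifluoromethanesulfonate | COc1cccc(OS(=O)(=O)C(F)(F)F)c1[Si](C)(C)C | starting material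
2 | pentane-2,4-dione (acetylacetone) | CC(=O)CC(C)=O | starting material
3 | 3-methoxybenzyne | COC1=CC=CC#C1 | intermediate
4 | 1-(2-acetyl-3-methoxyphenyl)propan-2-one | COc1cccc(CC(C)=O)c1C(C)=O | intermediate
5 | 8-methoxy-3-methylnaphthalen-1-ol | COc1cccc2cc(C)cc(O)c12 | intermediate
6 | 8-methoxy-3-methylnaphthalen-1-yl 2,2-dimethylpropanoate | COc1cccc2cc(C)cc(OC(=O)C(C)(C)C)c12 | intermediate
7 | 5-bromo-8-methoxy-3-methylnaphthalen-1-yl 2,2-dimethylpropanoate | COc1ccc(Br)c2cc(C)cc(OC(=O)C(C)(C)C)c12 | intermediate
8 | 3-bromo-4-hydroxy-5-methoxybenzaldehyde (5-bromovanillin) | COc1cc(C=O)cc(Br)c1O | starting material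
9 | 3-bromo-4-hydroxy-5-methoxyphenyl formate | COc1cc(OC=O)cc(Br)c1O | intermediate
10 | 2-bromo-6-methoxybenzene-1,4-diol | COc1cc(O)cc(Br)c1O | intermediate
11 | 1-bromo-3-methoxy-2,5-bis(methoxymethoxy)benzene | COc1cc(OCOC)cc(Br)c1OCOC | intermediate
12 | [3-methoxy-2,5-bis(methoxymethoxy)phenyl]lithium | COc1cc(OCOC)cc([Li])c1OCOC | intermediate
13 | [3-methoxy-2,5-bis(methoxymethoxy)phenyl]trimethylsilane | COc1cc(OCOC)cc([Si](C)(C)C)c1OCOC | intermediate
14 | [2-methoxy-3,6-bis(methoxymethoxy)-4-(trimethylsilyl)phenyl]lithium | COc1c([Li])c(OCOC)cc([Si](C)(C)C)c1OCOC | intermediate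
15 | chloro[2-methoxy-3,6-bis(methoxymethoxy)-4-(trimethylsilyl)phenyl]zinc | COc1c([Zn]Cl)c(OCOC)cc([Si](C)(C)C)c1OCOC | intermediate
16 | 8-methoxy-5-[2-methoxy-3,6-bis(methoxymethoxy)-4-(trimethylsilyl)phenyl]-3-methylnaphthalen-1-yl 2,2-dimethylpropanoate | COc1c(-c2ccc(OC)c3c(OC(=O)C(C)(C)C)cc(C)cc23)c(OCOC)cc([Si](C)(C)C)c1OCOC | intermediate
17 | 5-[3,6-dihydroxy-2-methoxy-4-(trimethylsilyl)phenyl]-8-methoxy-3-methylnaphthalen-1-yl 2,2-dimethylpropanoate | COc1c(-c2ccc(OC)c3c(OC(=O)C(C)(C)C)cc(C)cc23)c(O)cc([Si](C)(C)C)c1O | intermediate
18 | 8-methoxy-5-[2-methoxy-3,6-bis(trifluoromethanesulfonyloxy)-4-(trimethylsilyl)phenyl]-3-methylnaphthalen-1-yl 2,2-dimethylpropanoate | COc1c(-c2ccc(OC)c3c(OC(=O)C(C)(C)C)cc(C)cc23)c(OS(=O)(=O)C(F)(F)F)cc([Si](C)(C)C)c1OS(=O)(=O)C(F)(F)F | intermediate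
19 | 5-[3,4-didehydro-2-methoxy-6-(trifluoromethanesulfonyloxy)phenyl]-8-methoxy-3-methylnaphthalen-1-yl 2,2-dimethylpropanoate (aryne, C4a≡C8a) | COC1=C(c2ccc(OC)c3c(OC(=O)C(C)(C)C)cc(C)cc23)C(OS(=O)(=O)C(F)(F)F)=CC#C1 | intermediate
20 | 5-[3-acetyl-2-methoxy-4-(2-oxopropyl)-6-(trifluoromethanesulfonyloxy)phenyl]-8-methoxy-3-methylnaphthalen-1-yl 2,2-dimethylpropanoate | COc1c(-c2ccc(OC)c3c(OC(=O)C(C)(C)C)cc(C)cc23)c(OS(=O)(=O)C(F)(F)F)cc(CC(C)=O)c1C(C)=O | intermediate
21 | 5-{3-acetyl-4-[(2S)-2-aminopropyl]-2-methoxy-6-(trifluoromethanesulfonyloxy)phenyl}-8-methoxy-3-methylnaphthalen-1-yl 2,2-dimethylpropanoate | COc1c(-c2ccc(OC)c3c(OC(=O)C(C)(C)C)cc(C)cc23)c(OS(=O)(=O)C(F)(F)F)cc(C[C@H](C)N)c1C(C)=O | intermediate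
22 | 8-methoxy-5-[(3S)-8-methoxy-1,3-dimethyl-6-(trifluoromethanesulfonyloxy)-3,4-dihydroisoquinolin-7-yl]-3-methylnaphthalen-1-yl 2,2-dimethylpropanoate | COc1c2c(cc(OS(=O)(=O)C(F)(F)F)c1-c1ccc(OC)c3c(OC(=O)C(C)(C)C)cc(C)cc13)C[C@H](C)N=C2C | intermediate
23 | (3S)-7-(5-hydroxy-4-methoxy-7-methylnaphthalen-1-yl)-8-methoxy-1,3-dimethyl-3,4-dihydroisoquinolin-6-ol | COc1c2c(cc(O)c1-c1ccc(OC)c3c(O)cc(C)cc13)C[C@H](C)N=C2C | target

## Step count and least certain steps

Total step count: 12. Longest linear sequence: 9 steps (steps 4 to 12 from 8; equally steps 1 to 3 and 7 to 12 from 1).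

**Step 10 (key step).** Three processes are most likely to go wrong.
- Base-mediated intramolecular aldol condensation of the product diketone under the fluoride conditions, the same process that step 1 uses on purpose.
- Erosion of the regioselectivity of the enolate addition, because the triflate on C6 pulls weakly against the C8 methoxy group.
- Fluoride- or enolate-induced acyl transfer from the pivalate, followed by O-arylation of the freed naphtholate by the aryne.

The fallback sets out from 18 and comes back at 22, and it also replaces step 11. The aryne is generated from 18 as before in the presence of 2, and aqueous ammonia is added to the same flask, so that the diketone is taken at once into the fully aromatic 8-methoxy-5-[8-methoxy-1,3-dimethyl-6-(trifluoromethanesulfonyloxy)isoquinolin-7-yl]-3-methylnaphthalen-1-yl 2,2-dimethylpropanoate F1. The pyridine ring is then dearomatised by asymmetric hydrogenation ([Ir(cod)Cl]2, a chiral bisphosphine in the enantiomer that leads to 3S, a halogen activator, H2), which should give the cis-(1R,3S)-tetrahydroisoquinoline F2. N-Chlorination with N-chlorosuccinimide gives the N-chloroamine F3, and dehydrochlorination with DBU towards the benzylic C1 gives the conjugated imine 22; the C1 stereocentre is erased and C3 stays.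

**Step 11.** The enzyme may not accept so bulky and lipophilic a ketone, the substrate may be poorly soluble in the buffer, and the enzyme may discriminate kinetically between the two rotamers about the axis. The fallback sets out from 20 and comes back at 22. Condensation of the 2-oxopropyl ketone with (R)-tert-butanesulfinamide and Ti(OEt)4 should leave the hindered acetyl group untouched and give the N-sulfinyl ketimine F4. Reduction with LiBH(s-Bu)3 at −78 °C should give the (S)-configured sulfinamide F5, whose diastereomer can be removed by chromatography. HCl in methanol followed by NaHCO3 frees amine 21, which cyclises to 22.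

**Step 7.** The lithiation may be incomplete or go astray (lateral metalation at a silicon methyl group), reductive elimination to the tri-ortho-substituted biaryl may be slow enough for protodezincation to compete, and residual organolithium may attack the pivalate. The fallback sets out from 13 and 7 and comes back at 16, with the roles of the partners reversed. Aryllithium 14 is quenched with iodine to [4-iodo-3-methoxy-2,5-bis(methoxymethoxy)phenyl]trimethylsilane F6. Bromide 7 is converted by Miyaura borylation (B2pin2, Pd(dppf)Cl2, KOAc) into 8-methoxy-3-methyl-5-(4,4,5,5-tetramethyl-1,3,2-dioxaborolan-2-yl)naphthalen-1-yl 2,2-dimethylpropanoate F7. A Suzuki–Miyaura coupling of F6 and F7 (Pd(OAc)2, SPhos, K3PO4, toluene/water) gives 16.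

**Step 3.** Bromination may also occur at C1' (para to the acylated oxygen, ortho to the methyl group), or twice. The fallback sets out from 6 and comes back at 16. Thianthrenation of 6 (thianthrene S-oxide, trifluoroacetic anhydride, HBF4·OEt2, MeCN) is far more para-selective than bromination and should give 5-[4-methoxy-7-methyl-5-(pivaloyloxy)naphthalen-1-yl]thianthren-5-ium tetrafluoroborate F8, which takes the place of 7 as the electrophile in the Negishi coupling of step 7 with 15.

## Further compounds

F1 | step 10 | 8-methoxy-5-[8-methoxy-1,3-dimethyl-6-(trifluoromethanesulfonyloxy)isoquinolin-7-yl]-3-methylnaphthalen-1-yl 2,2-dimethylpropanoate | COc1c2c(C)nc(C)cc2cc(OS(=O)(=O)C(F)(F)F)c1-c1ccc(OC)c2c(OC(=O)C(C)(C)C)cc(C)cc12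
F2 | step 10 | 8-methoxy-5-[(1R,3S)-8-methoxy-1,3-dimethyl-6-(trifluoromethanesulfonyloxy)-1,2,3,4-tetrahydroisoquinolin-7-yl]-3-methylnaphthalen-1-yl 2,2-dimethylpropanoate | COc1c2c(cc(OS(=O)(=O)C(F)(F)F)c1-c1ccc(OC)c3c(OC(=O)C(C)(C)C)cc(C)cc13)C[C@H](C)N[C@@H]2C
F3 | step 10 | 5-[(1R,3S)-2-chloro-8-methoxy-1,3-dimethyl-6-(trifluoromethanesulfonyloxy)-1,2,3,4-tetrahydroisoquinolin-7-yl]-8-methoxy-3-methylnaphthalen-1-yl 2,2-dimethylpropanoate | COc1c2c(cc(OS(=O)(=O)C(F)(F)F)c1-c1ccc(OC)c3c(OC(=O)C(C)(C)C)cc(C)cc13)C[C@H](C)N(Cl)[C@@H]2C
F4 | step 11 | 5-{3-acetyl-4-[2-{[(R)-tert-butylsulfinyl]imino}propyl]-2-methoxy-6-(trifluoromethanesulfonyloxy)phenyl}-8-methoxy-3-methylnaphthalen-1-yl 2,2-dimethylpropanoate | COc1c(-c2ccc(OC)c3c(OC(=O)C(C)(C)C)cc(C)cc23)c(OS(=O)(=O)C(F)(F)F)cc(CC(C)=N[S@](=O)C(C)(C)C)c1C(C)=O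
F5 | step 11 | 5-{3-acetyl-4-[(2S)-2-{[(R)-tert-butylsulfinyl]amino}propyl]-2-methoxy-6-(trifluoromethanesulfonyloxy)phenyl}-8-methoxy-3-methylnaphthalen-1-yl 2,2-dimethylpropanoate | COc1c(-c2ccc(OC)c3c(OC(=O)C(C)(C)C)cc(C)cc23)c(OS(=O)(=O)C(F)(F)F)cc(C[C@H](C)N[S@](=O)C(C)(C)C)c1C(C)=O
F6 | step 7 | [4-iodo-3-methoxy-2,5-bis(methoxymethoxy)phenyl]trimethylsilane | COc1c(I)c(OCOC)cc([Si](C)(C)C)c1OCOC
F7 | step 7 | 8-methoxy-3-methyl-5-(4,4,5,5-tetramethyl-1,3,2-dioxaborolan-2-yl)naphthalen-1-yl 2,2-dimethylpropanoate | COc1ccc(B2OC(C)(C)C(C)(C)O2)c2cc(C)cc(OC(=O)C(C)(C)C)c12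
F8 | step 3 | 5-[4-methoxy-7-methyl-5-(pivaloyloxy)naphthalen-1-yl]thianthren-5-ium tetrafluoroborate | COc1ccc([S+]2c3ccccc3Sc3ccccc32)c2cc(C)cc(OC(=O)C(C)(C)C)c12.F[B-](F)(F)F
A1 | alternative 1 | N-{(2S)-1-[3-(benzyloxy)-5-methoxyphenyl]propan-2-yl}acetamide | COc1cc(C[C@H](C)NC(C)=O)cc(OCc2ccccc2)c1
A2 | alternative 1 | (3S)-6-(benzyloxy)-7-iodo-8-methoxy-1,3-dimethyl-3,4-dihydroisoquinoline | COc1c2c(cc(OCc3ccccc3)c1I)C[C@H](C)N=C2C
A3 | alternative 2 | (3S)-8-methoxy-1,3-dimethyl-3,4-dihydroisoquinolin-6-ol | COc1c2c(cc(O)c1)C[C@H](C)N=C2C
A4 | alternative 3 | 1,2-didehydro-4-methoxy-5-(methoxymethoxy)-7-methylnaphthalene | COC1=CC#CC2=C1C(OCOC)=CC(C)=C2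
A5 | alternative 3 | {2-methoxy-4-[4-methoxy-5-(methoxymethoxy)-7-methylnaphthalen-2-yl]-3,6-bis(methoxymethoxy)phenyl}trimethylsilane (aryl bonded to C7' instead of C8') | COCOc1cc([Si](C)(C)C)c(OCOC)c(OC)c1-c1cc(OC)c2c(OCOC)cc(C)cc2c1
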